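**Strategy**

Isorawsonol is disconnected at the diarylmethane bond between the benzylic CH2 on C6 of ring A (the hexasubstituted ring bearing CH2OH on C1) and C1' of ring B (the pentasubstituted bromocatechol ring). The key step exploits two para relationships: this CH2 lies para to the C3 hydroxyl of ring A, and C1' lies para to the C4' oxygen of ring B. Its precursor is a 6-hydroxyphthalide whose lactone ties C1 (as carbonyl) to the C6 CH2; acid opens it to a p-quinone methide that is captured by a ring-B diarylmethane (C4'-OMe, C5'-OPiv) para to methoxy, forging the bond and unmasking the future CH2OH carbon as CO2H in one operation.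

Key step: step 5

Remark: the target has no stereocentre and is achiral, so no enantiocontrol is needed; the racemic intermediates 3 and 8 lose their only stereocentre in the step that forms them.

Numbering used: ring A C1 (CH2OH), C2 (CH2Ar), C3 (OH), C4 (OH), C5 (Br), C6 (CH2 to ring B); ring B C1' (bonded to that CH2), C2' (H), C3' (Br), C4' (OH), C5' (OH), C6' (CH2Ar); Ar = 3-bromo-4-hydroxyphenyl.

**Route**

Step 1
Reactants: 1 methyl 3-hydroxy-4-methoxybenzoate (methyl isovanillate); 2 3-bromo-4-methoxybenzaldehyde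
Product: 4 methyl 2-(3-bromo-4-methoxybenzyl)-3-hydroxy-4-methoxybenzoate, via dioxaborin 3 (not isolated)
Conditions: PhB(OH)2 (1.2 equiv), EtCO2H (cat.), toluene, reflux, Dean–Stark; then Et3SiH, TFA, CH2Cl2, 0 °C → rt
Reagents that add atoms: none
Why: Phenylboronic-acid-templated ortho-specific hydroxyalkylation of a phenol (benzodioxaborin formation) delivers the aldehyde to C2, the only free ortho carbon of 1, and ionic hydrogenation of the benzylic C–O bond of 3 then gives the ortho-benzylphenol.

Step 2
Reactants: 4 methyl 2-(3-bromo-4-methoxybenzyl)-3-hydroxy-4-methoxybenzoate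
Product: 6 7-(3-bromo-4-methoxybenzyl)-6-hydroxy-5-methoxyisobenzofuran-1(3H)-one, via hydroxymethyl ester 5 (not isolated)
Conditions: aq. HCHO (excess), NaOH, H2O/THF, rt; then aq. HCl, 40 °C
Reagents that add atoms: formaldehyde, C=O
Why: Lederer–Manasse hydroxymethylation: the phenoxide of 4 has only its para position (C6) free, so formaldehyde should enter there, and the benzylic alcohol 5 lactonises onto the neighbouring ester (phthalide formation).

Step 3
Reactants: 7 2-methoxyphenol (guaiacol); 2 3-bromo-4-methoxybenzaldehyde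
Product: 9 2-(3-bromo-4-methoxybenzyl)-6-methoxyphenol, via dioxaborin 8 (not isolated)
Conditions: PhB(OH)2 (1.1 equiv), EtCO2H (cat.), toluene, reflux, Dean–Stark; then Et3SiH, TFA, CH2Cl2, 0 °C → rt
Reagents that add atoms: none
Why: The same boronic-acid-templated ortho-hydroxyalkylation and ionic hydrogenation on electron-rich guaiacol, whose single free ortho position places the benzyl group next to the hydroxyl.

Step 4
Reactants: 9 2-(3-bromo-4-methoxybenzyl)-6-methoxyphenol
Product: 10 2-(3-bromo-4-methoxybenzyl)-6-methoxyphenyl pivalate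
Conditions: PivCl, Et3N, DMAP (cat.), CH2Cl2, 0 °C → rt
Reagents that add atoms: pivaloyl chloride, CC(C)(C)C(=O)Cl
Why: DMAP-catalysed O-acylation; the pivalate switches off the C5' oxygen as a para director so that the methoxy group alone steers the electrophiles of steps 5 and 7.

Step 5
Reactants: 6 7-(3-bromo-4-methoxybenzyl)-6-hydroxy-5-methoxyisobenzofuran-1(3H)-one; 10 2-(3-bromo-4-methoxybenzyl)-6-methoxyphenyl pivalate
Product: 12 2-(3-bromo-4-methoxybenzyl)-6-[2-(3-bromo-4-methoxybenzyl)-4-methoxy-3-(pivaloyloxy)benzyl]-3-hydroxy-4-methoxybenzoic acid, via quinone methide acid 11 (not isolated)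
Conditions: 6 (1.0 equiv), 10 (1.3 equiv), TfOH (10 mol%), HFIP/CH2Cl2, 0 °C → rt
Reagents that add atoms: none
Why: TfOH in HFIP protonates the lactone carbonyl of 6 and the C3–O bond ionises with push from the para hydroxyl, giving the (O-protonated) p-quinone methide 11 with the carboxyl set free; arene 10 attacks its exocyclic CH2 through C1' and rearomatisation gives acid 12. The closest known reaction types are the acid-mediated Friedel–Crafts (1,6-) addition of electron-rich arenes to p-quinone methides generated from 4-hydroxybenzyl alcohols or esters and the Friedel–Crafts opening of phthalides to 2-benzylbenzoic acids. No ring is closed and no stereocentre is formed. Chemoselectivity between the two neighbouring benzylic carbons of ring A is built into the lactone: only the C6 carbon carries a leaving group para to a free hydroxyl, while the C1 carbon is a carbonyl. Site selectivity on 10 rests on the C4' methoxy group as the only conjugated donor: C1' is para to it, C3' is shielded by the O-methyl group that the flanking pivalate forces to that side, C2' is para only to the weakly donating pivalate, and both bromoanisole rings are deactivated. The product acid has no leaving group left and should not react further.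

Step 6
Reactants: 12 2-(3-bromo-4-methoxybenzyl)-6-[2-(3-bromo-4-methoxybenzyl)-4-methoxy-3-(pivaloyloxy)benzyl]-3-hydroxy-4-methoxybenzoic acid
Product: 13 methyl 2-(3-bromo-4-methoxybenzyl)-6-[2-(3-bromo-4-methoxybenzyl)-4-methoxy-3-(pivaloyloxy)benzyl]-3,4-dimethoxybenzoate
Conditions: MeI (excess), K2CO3, DMF, rt → 40 °C
Reagents that add atoms: iodomethane, CI
Why: Williamson O-methylation of the phenol and SN2 esterification of the carboxylate cap the oxidation-prone 2,4,6-trisubstituted phenol before bromination and give an ester that is easy to reduce; the aryl pivalate is inert to K2CO3/MeI.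

Step 7
Reactants: 13 methyl 2-(3-bromo-4-methoxybenzyl)-6-[2-(3-bromo-4-methoxybenzyl)-4-methoxy-3-(pivaloyloxy)benzyl]-3,4-dimethoxybenzoate
Product: 14 methyl 5-bromo-2-(3-bromo-4-methoxybenzyl)-6-[5-bromo-2-(3-bromo-4-methoxybenzyl)-4-methoxy-3-(pivaloyloxy)benzyl]-3,4-dimethoxybenzoate
Conditions: NBS (2.2 equiv), HFIP, 0 °C → rt, dark
Reagents that add atoms: N-bromosuccinimide, O=C1CCC(=O)N1Br
Why: Electrophilic aromatic bromination: ring A has a single free position (C5, ortho to the C4 methoxy) and ring B should react at C3', ortho to its only conjugated methoxy and para to the C6' benzyl group, whereas C2' (para to the pivalate) and the already brominated anisole rings are far less activated.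

Step 8
Reactants: 14 methyl 5-bromo-2-(3-bromo-4-methoxybenzyl)-6-[5-bromo-2-(3-bromo-4-methoxybenzyl)-4-methoxy-3-(pivaloyloxy)benzyl]-3,4-dimethoxybenzoate
Product: 15 methyl 5-bromo-2-(3-bromo-4-hydroxybenzyl)-6-[5-bromo-2-(3-bromo-4-hydroxybenzyl)-4-hydroxy-3-(pivaloyloxy)benzyl]-3,4-dihydroxybenzoate
Conditions: BBr3 (excess), CH2Cl2, −78 → 0 °C; ice-water quench
Reagents that add atoms: none
Why: BBr3 cleavage of the five aryl methyl ethers (Lewis adduct, then SN2 at methyl by bromide) is standard for polybrominated diarylmethanes; C1 is kept at the ester level so that no benzylic alcohol meets BBr3, and the hindered methyl ester and the aryl pivalate are expected to survive at ≤0 °C (their partial loss or a pivaloyl shift between the ring-B oxygens would be harmless for step 9).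

Step 9
Reactants: 15 methyl 5-bromo-2-(3-bromo-4-hydroxybenzyl)-6-[5-bromo-2-(3-bromo-4-hydroxybenzyl)-4-hydroxy-3-(pivaloyloxy)benzyl]-3,4-dihydroxybenzoate
Product: 16 isorawsonol, 3-bromo-4-[5-bromo-2-(3-bromo-4-hydroxybenzyl)-3,4-dihydroxybenzyl]-6-(3-bromo-4-hydroxybenzyl)-5-(hydroxymethyl)benzene-1,2-diol
Conditions: DIBAL-H (excess), THF, −78 → 0 °C; aq. Rochelle salt, pH about 5–6, no methanol
Reagents that add atoms: none
Why: Hydride reduction with DIBAL-H converts the hindered methyl ester into the benzylic alcohol and removes the pivalate reductively in the same operation without touching aryl bromides, and the cold, near-neutral, methanol-free work-up protects the p-hydroxybenzyl alcohol from quinone-methide solvolysis.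

**Compound list**

1 | methyl 3-hydroxy-4-methoxybenzoate (methyl isovanillate) | COC(=O)c1ccc(OC)c(O)c1 | starting material
2 | 3-bromo-4-methoxybenzaldehyde | COc1ccc(C=O)cc1Br | starting material
3 | methyl 4-(3-bromo-4-methoxyphenyl)-8-methoxy-2-phenyl-4H-1,3,2-benzodioxaborine-5-carboxylate (racemic) | COC(=O)c1ccc(OC)c2OB(c3ccccc3)OC(c3ccc(OC)c(Br)c3)c12 | intermediate (not isolated)
4 | methyl 2-(3-bromo-4-methoxybenzyl)-3-hydroxy-4-methoxybenzoate | COC(=O)c1ccc(OC)c(O)c1Cc1ccc(OC)c(Br)c1 | intermediate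
5 | methyl 2-(3-bromo-4-methoxybenzyl)-3-hydroxy-6-(hydroxymethyl)-4-methoxybenzoate | COC(=O)c1c(CO)cc(OC)c(O)c1Cc1ccc(OC)c(Br)c1 | intermediate (not isolated)
6 | 7-(3-bromo-4-methoxybenzyl)-6-hydroxy-5-methoxyisobenzofuran-1(3H)-one | O=C1OCc2cc(OC)c(O)c(Cc3ccc(OC)c(Br)c3)c12 | intermediate
7 | 2-methoxyphenol (guaiacol) | COc1ccccc1O | starting material
8 | 4-(3-bromo-4-methoxyphenyl)-8-methoxy-2-phenyl-4H-1,3,2-benzodioxaborine (racemic) | COc1cccc2C(c3ccc(OC)c(Br)c3)OB(c3ccccc3)Oc12 | intermediate (not isolated)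
9 | 2-(3-bromo-4-methoxybenzyl)-6-methoxyphenol | COc1cccc(Cc2ccc(OC)c(Br)c2)c1O | intermediate
10 | 2-(3-bromo-4-methoxybenzyl)-6-methoxyphenyl pivalate | COc1cccc(Cc2ccc(OC)c(Br)c2)c1OC(=O)C(C)(C)C | intermediate
11 | 2-(3-bromo-4-methoxybenzyl)-4-methoxy-6-methylidene-3-oxocyclohexa-1,4-diene-1-carboxylic acid (p-quinone methide) | C=C1C=C(OC)C(=O)C(Cc2ccc(OC)c(Br)c2)=C1C(=O)O | intermediate (not isolated)
12 | 2-(3-bromo-4-methoxybenzyl)-6-[2-(3-bromo-4-methoxybenzyl)-4-methoxy-3-(pivaloyloxy)benzyl]-3-hydroxy-4-methoxybenzoic acid | OC(=O)c1c(Cc2ccc(OC)c(Br)c2)c(O)c(OC)cc1Cc1ccc(OC)c(OC(=O)C(C)(C)C)c1Cc1ccc(OC)c(Br)c1 | intermediate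
13 | methyl 2-(3-bromo-4-methoxybenzyl)-6-[2-(3-bromo-4-methoxybenzyl)-4-methoxy-3-(pivaloyloxy)benzyl]-3,4-dimethoxybenzoate | COC(=O)c1c(Cc2ccc(OC)c(Br)c2)c(OC)c(OC)cc1Cc1ccc(OC)c(OC(=O)C(C)(C)C)c1Cc1ccc(OC)c(Br)c1 | intermediate
14 | methyl 5-bromo-2-(3-bromo-4-methoxybenzyl)-6-[5-bromo-2-(3-bromo-4-methoxybenzyl)-4-methoxy-3-(pivaloyloxy)benzyl]-3,4-dimethoxybenzoate | COC(=O)c1c(Cc2ccc(OC)c(Br)c2)c(OC)c(OC)c(Br)c1Cc1cc(Br)c(OC)c(OC(=O)C(C)(C)C)c1Cc1ccc(OC)c(Br)c1 | intermediate
15 | methyl 5-bromo-2-(3-bromo-4-hydroxybenzyl)-6-[5-bromo-2-(3-bromo-4-hydroxybenzyl)-4-hydroxy-3-(pivaloyloxy)benzyl]-3,4-dihydroxybenzoate | COC(=O)c1c(Cc2ccc(O)c(Br)c2)c(O)c(O)c(Br)c1Cc1cc(Br)c(O)c(OC(=O)C(C)(C)C)c1Cc1ccc(O)c(Br)c1 | intermediate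
16 | isorawsonol (achiral) | OCc1c(Cc2ccc(O)c(Br)c2)c(O)c(O)c(Br)c1Cc1cc(Br)c(O)c(O)c1Cc1ccc(O)c(Br)c1 | target

**Step count**

Total step count: 9.
Longest linear sequence: 7 steps (1 → 4 → 6 → 12 → 13 → 14 → 15 → 16; the ring-B branch 7 → 9 → 10 → 12 → … is equally long).

**Steps most likely to fail, with fallbacks**

Step 5 (key step). The lactone may ionise too slowly, or the benzylic cation may be captured with poor site selectivity (ortho to the methoxy group, or by a bromoanisole ring), or the acid may trigger benzyl transfer between rings. The fallback replaces the quinone-methide activation by a classical benzylic-halide Friedel–Crafts reaction. It sets out from 6 (with 10 unchanged) and returns at 13. Compound 6 is O-methylated (MeI, K2CO3, DMF) to 7-(3-bromo-4-methoxybenzyl)-5,6-dimethoxyisobenzofuran-1(3H)-one F1. The lactone is opened with Ph3PBr2 (chlorobenzene, 120 °C) to 2-(3-bromo-4-methoxybenzyl)-6-(bromomethyl)-3,4-dimethoxybenzoyl bromide F2, which is quenched with methanol to methyl 2-(3-bromo-4-methoxybenzyl)-6-(bromomethyl)-3,4-dimethoxybenzoate F3. Silver-triflate-promoted benzylation of 10 with F3 (AgOTf, CH2Cl2, −40 → 0 °C) should give 13 directly, and the route continues with step 7.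

Step 1. The boron-templated delivery of the aldehyde to the crowded ortho carbon next to the ester may stall, leaving unreacted phenol. The fallback uses directed ortho-metalation instead; it sets out from 1 and returns at 6. Compound 1 is protected (MOMCl, iPr2NEt, CH2Cl2) as methyl 4-methoxy-3-(methoxymethoxy)benzoate F4 and saponified (LiOH, THF/H2O; then HCl) to 4-methoxy-3-(methoxymethoxy)benzoic acid F5. Lithiation (s-BuLi, TMEDA, THF, −78 °C) should occur at C2, between the carboxylate and the OMOM group. Addition to aldehyde 2 gives racemic 2-[(3-bromo-4-methoxyphenyl)(hydroxy)methyl]-4-methoxy-3-(methoxymethoxy)benzoic acid F6, which closes on mild acidic work-up to racemic 3-(3-bromo-4-methoxyphenyl)-5-methoxy-4-(methoxymethoxy)isobenzofuran-1(3H)-one F7. Ionic hydrogenation (Et3SiH, TFA, CH2Cl2) opens the doubly benzylic lactone C–O bond and removes the MOM group, giving 2-(3-bromo-4-methoxybenzyl)-3-hydroxy-4-methoxybenzoic acid F8. Hydroxymethylation under the conditions of step 2 gives 2-(3-bromo-4-methoxybenzyl)-3-hydroxy-6-(hydroxymethyl)-4-methoxybenzoic acid F9, which lactonises on acidification to 6.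

Step 7. Ring B may be brominated with insufficient site discrimination (attack at C2'), the crowded C5 of ring A may react incompletely, or forcing conditions may over-brominate the bromoanisole rings. The fallback changes the directing groups from methoxy to free hydroxyl by reversing the order of deprotection and bromination; it sets out from 13 and returns at 15. Compound 13 is demethylated first (BBr3, CH2Cl2, −78 → 0 °C) to methyl 2-(3-bromo-4-hydroxybenzyl)-6-[2-(3-bromo-4-hydroxybenzyl)-4-hydroxy-3-(pivaloyloxy)benzyl]-3,4-dihydroxybenzoate F10. Phenol-directed ortho-bromination (NBS, 2.0 equiv, THF/MeCN, −40 °C) should then give 15. C5 is the only free position of ring A and is ortho to the C4 hydroxyl; C3' is ortho to the free C4' hydroxyl, whose para position is blocked; the bromophenol rings are strongly deactivated.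

**Further compounds**

F1 | step 5 | 7-(3-bromo-4-methoxybenzyl)-5,6-dimethoxyisobenzofuran-1(3H)-one | O=C1OCc2cc(OC)c(OC)c(Cc3ccc(OC)c(Br)c3)c12
F2 | step 5 | 2-(3-bromo-4-methoxybenzyl)-6-(bromomethyl)-3,4-dimethoxybenzoyl bromide | O=C(Br)c1c(CBr)cc(OC)c(OC)c1Cc1ccc(OC)c(Br)c1
F3 | step 5 | methyl 2-(3-bromo-4-methoxybenzyl)-6-(bromomethyl)-3,4-dimethoxybenzoate | COC(=O)c1c(CBr)cc(OC)c(OC)c1Cc1ccc(OC)c(Br)c1
F4 | step 1 | methyl 4-methoxy-3-(methoxymethoxy)benzoate | COCOc1cc(C(=O)OC)ccc1OC
F5 | step 1 | 4-methoxy-3-(methoxymethoxy)benzoic acid | COCOc1cc(C(=O)O)ccc1OC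
F6 | step 1 | 2-[(3-bromo-4-methoxyphenyl)(hydroxy)methyl]-4-methoxy-3-(methoxymethoxy)benzoic acid (racemic) | OC(=O)c1ccc(OC)c(OCOC)c1C(O)c1ccc(OC)c(Br)c1
F7 | step 1 | 3-(3-bromo-4-methoxyphenyl)-5-methoxy-4-(methoxymethoxy)isobenzofuran-1(3H)-one (racemic) | O=C1OC(c2ccc(OC)c(Br)c2)c2c(OCOC)c(OC)ccc12
F8 | step 1 | 2-(3-bromo-4-methoxybenzyl)-3-hydroxy-4-methoxybenzoic acid | OC(=O)c1ccc(OC)c(O)c1Cc1ccc(OC)c(Br)c1
F9 | step 1 | 2-(3-bromo-4-methoxybenzyl)-3-hydroxy-6-(hydroxymethyl)-4-methoxybenzoic acid | OC(=O)c1c(CO)cc(OC)c(O)c1Cc1ccc(OC)c(Br)c1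
F10 | step 7 | methyl 2-(3-bromo-4-hydroxybenzyl)-6-[2-(3-bromo-4-hydroxybenzyl)-4-hydroxy-3-(pivaloyloxy)benzyl]-3,4-dihydroxybenzoate | COC(=O)c1c(Cc2ccc(O)c(Br)c2)c(O)c(O)cc1Cc1ccc(O)c(OC(=O)C(C)(C)C)c1Cc1ccc(O)c(Br)c1
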